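**Retrosynthetic overview**

1. Gericudranin E (16) ⇐ 15 by one hydrogenolysis that removes four benzyl ethers and a bromine blocker at C8.
2. 15 ⇐ chalcone 9 in one flask: catalytic asymmetric 6-endo oxa-Michael closure of ring C (chalcone → (2S)-flavanone, as chalcone isomerase does), then oxygenation of C3 anti to the aryl group (as flavanone 3-hydroxylase does). C2 comes from the catalyst, C3 from C2.
3. 9 ⇐ methyl ketone 7 + aldehyde 8 (Claisen–Schmidt).
4. 7 ⇐ 5 + 4-(benzyloxy)benzyl cation (Friedel–Crafts, the protected form of the quinone-methide benzylation). Bromine ortho to the free OH leaves only the carbon that becomes C6. 5 ⇐ phloroacetophenone 1.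
5. Rings A and B and the benzyl ring are bought as benzenes; ring C is the only ring formed (step 5).

The step 5 catalyst is the N-[3,5-bis(trifluoromethyl)phenyl]thiourea of 9-amino-9-deoxy-9-epiquinine or 9-amino-9-deoxy-9-epiquinidine; the pseudo-enantiomer that gives the (2S)-flavanone is chosen by a test run.

**Route**

Step 1
Reactants: 1 2',4',6'-trihydroxyacetophenone; 2 benzyl bromide
Product: 3 1-[2,4-bis(benzyloxy)-6-hydroxyphenyl]ethan-1-one
Conditions: BnBr (2.1 equiv), K2CO3 (2.2 equiv), DMF, 0 °C to rt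
Reagents that add atoms: benzyl bromide, BrCc1ccccc1
Why: Williamson ether synthesis: the 4-OH and one of the two equivalent ortho OH groups are benzylated, while the last ortho OH, now locked in a hydrogen bond to the acetyl carbonyl, is too weak a nucleophile to react with the limited bromide; no stereocentre.

Step 2
Reactants: 3 1-[2,4-bis(benzyloxy)-6-hydroxyphenyl]ethan-1-one; 4 N-bromosuccinimide
Product: 5 1-[4,6-bis(benzyloxy)-3-bromo-2-hydroxyphenyl]ethan-1-one
Conditions: NBS (1.0 equiv), CH2Cl2, 0 °C, dark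
Reagents that add atoms: N-bromosuccinimide, O=C1CCC(=O)N1Br
Why: Electrophilic aromatic bromination: the carbon between the free chelated OH and one OBn is attacked in preference to the more crowded carbon between two OBn groups (the usual ortho-to-OH selectivity of 2-hydroxy-4,6-dialkoxyacetophenones), which places a removable blocker on the future C8; no stereocentre.

Step 3
Reactants: 5 1-[4,6-bis(benzyloxy)-3-bromo-2-hydroxyphenyl]ethan-1-one; 6 [4-(benzyloxy)phenyl]methanol
Product: 7 1-[2,4-bis(benzyloxy)-3-[4-(benzyloxy)benzyl]-5-bromo-6-hydroxyphenyl]ethan-1-one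
Conditions: Sc(OTf)3 (5 mol %), CH2Cl2–(CF3)2CHOH 4:1, rt, 6 (1.2 equiv) added over 2 h
Reagents that add atoms: [4-(benzyloxy)phenyl]methanol, OCc1ccc(OCc2ccccc2)cc1
Why: Friedel–Crafts benzylation through the 4-(benzyloxy)benzyl cation (the protected counterpart of the p-quinone methide that nature is thought to use): the only C–H left on the phloroglucinol ring lies between the two OBn groups, so the benzyl group can only end up on the future C6, and any O-benzylation of the chelated phenol reverts under the acid; no stereocentre.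

Step 4
Reactants: 7 1-[2,4-bis(benzyloxy)-3-[4-(benzyloxy)benzyl]-5-bromo-6-hydroxyphenyl]ethan-1-one; 8 4-(benzyloxy)benzaldehyde
Product: 9 (E)-1-[2,4-bis(benzyloxy)-3-[4-(benzyloxy)benzyl]-5-bromo-6-hydroxyphenyl]-3-[4-(benzyloxy)phenyl]prop-2-en-1-one
Conditions: KOH (50% aq, excess), EtOH–THF, rt, 36 h; then dilute HCl
Reagents that add atoms: 4-(benzyloxy)benzaldehyde, O=Cc1ccc(OCc2ccccc2)cc1
Why: Claisen–Schmidt aldol condensation: the methyl ketone enolate adds to the non-enolisable aldehyde and E1cB loss of water gives the E-enone, while the 2'-phenoxide of the product does not cyclise in strong base and the aryl bromide and benzyl ethers are inert.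

Step 5
Reactants: 9 (E)-1-[2,4-bis(benzyloxy)-3-[4-(benzyloxy)benzyl]-5-bromo-6-hydroxyphenyl]-3-[4-(benzyloxy)phenyl]prop-2-en-1-one; 10 trimethylsilyl trifluoromethanesulfonate; 11 3-chloroperoxybenzoic acid
Product: 15 (2R,3R)-5,7-bis(benzyloxy)-6-[4-(benzyloxy)benzyl]-2-[4-(benzyloxy)phenyl]-8-bromo-3-hydroxychroman-4-one, via (2S)-flavanone 12 (not isolated), via silyl enol ether 13 (not isolated), via 3-silyloxy ketone 14 (not isolated)
Conditions: quinine- or quinidine-derived bifunctional thiourea (10 mol %, whichever delivers 12), toluene, 40 °C; then CH2Cl2, Et3N (1.3 equiv), Me3SiOTf (1.25 equiv), 0 °C; then mCPBA (1.5 equiv), NaHCO3, −20 °C; then citric acid, MeOH, rt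
Reagents that add atoms: 3-chloroperoxybenzoic acid, OOC(=O)c1cccc(Cl)c1
Why: Proposed new method: the quinuclidine nitrogen of the catalyst takes up the 2'-phenol proton while its thiourea N–H bonds hold the enone carbonyl, so the phenol adds 6-endo to one face of the β-carbon and closes ring C as the (2S)-flavanone 12 (the chalcone isomerase step, not reversed here because 5-alkoxyflavanones do not reopen under so weak a base), soft enolisation with Me3SiOTf/Et3N then gives silyl enol ether 13 without a free enolate that could open the ring and racemise C2, and the peracid puts oxygen on C3 on the face anti to the 2-aryl group (the flavanone 3-hydroxylase step) so that hydrolysis of 14 leaves the 2,3-trans (2R,3R) product; the closest known reactions are bifunctional cinchona-thiourea oxa-Michael cyclisations of α-ester-activated 2'-hydroxychalcones to flavanones and the Rubottom oxidation of flavanone silyl enol ethers to trans-dihydroflavonols.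

Step 6
Reactants: 15 (2R,3R)-5,7-bis(benzyloxy)-6-[4-(benzyloxy)benzyl]-2-[4-(benzyloxy)phenyl]-8-bromo-3-hydroxychroman-4-one
Product: 16 gericudranin E, (2R,3R)-3,5,7-trihydroxy-6-(4-hydroxybenzyl)-2-(4-hydroxyphenyl)chroman-4-one
Conditions: H2 (1 atm), Pd/C (10 wt %), NaOAc (1.5 equiv), THF–MeOH, rt
Reagents that add atoms: none
Why: Heterogeneous catalytic hydrogenolysis: Pd/C and H2 cleave the four benzyl aryl ethers and the aryl C–Br bond (sodium acetate takes up the HBr) and leave the hydrogen-bonded aryl ketone, the diarylmethane and the C2–O1 bond alone at 1 atm and room temperature, so neither stereocentre is touched.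

**Compound list**

1 | 2',4',6'-trihydroxyacetophenone | CC(=O)c1c(O)cc(O)cc1O | starting material
2 | benzyl bromide | BrCc1ccccc1 | starting material
3 | 1-[2,4-bis(benzyloxy)-6-hydroxyphenyl]ethan-1-one | CC(=O)c1c(O)cc(OCc2ccccc2)cc1OCc1ccccc1 | intermediate
4 | N-bromosuccinimide | O=C1CCC(=O)N1Br | starting material
5 | 1-[4,6-bis(benzyloxy)-3-bromo-2-hydroxyphenyl]ethan-1-one | CC(=O)c1c(O)c(Br)c(OCc2ccccc2)cc1OCc1ccccc1 | intermediate
6 | [4-(benzyloxy)phenyl]methanol | OCc1ccc(OCc2ccccc2)cc1 | starting material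
7 | 1-[2,4-bis(benzyloxy)-3-[4-(benzyloxy)benzyl]-5-bromo-6-hydroxyphenyl]ethan-1-one | CC(=O)c1c(O)c(Br)c(OCc2ccccc2)c(Cc2ccc(OCc3ccccc3)cc2)c1OCc1ccccc1 | intermediate
8 | 4-(benzyloxy)benzaldehyde | O=Cc1ccc(OCc2ccccc2)cc1 | starting material
9 | (E)-1-[2,4-bis(benzyloxy)-3-[4-(benzyloxy)benzyl]-5-bromo-6-hydroxyphenyl]-3-[4-(benzyloxy)phenyl]prop-2-en-1-one | O=C(/C=C/c1ccc(OCc2ccccc2)cc1)c1c(O)c(Br)c(OCc2ccccc2)c(Cc2ccc(OCc3ccccc3)cc2)c1OCc1ccccc1 | intermediate
10 | trimethylsilyl trifluoromethanesulfonate | C[Si](C)(C)OS(=O)(=O)C(F)(F)F | starting material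
11 | 3-chloroperoxybenzoic acid | OOC(=O)c1cccc(Cl)c1 | starting material
12 | (2S)-5,7-bis(benzyloxy)-6-[4-(benzyloxy)benzyl]-2-[4-(benzyloxy)phenyl]-8-bromochroman-4-one | O=C1c2c(c(Br)c(OCc3ccccc3)c(Cc3ccc(OCc4ccccc4)cc3)c2OCc2ccccc2)O[C@H](c2ccc(OCc3ccccc3)cc2)C1 | intermediate
13 | [(2S)-5,7-bis(benzyloxy)-6-[4-(benzyloxy)benzyl]-2-[4-(benzyloxy)phenyl]-8-bromo-2H-chromen-4-yl]oxy(trimethyl)silane | C[Si](C)(C)OC1=C[C@@H](c2ccc(OCc3ccccc3)cc2)Oc2c(Br)c(OCc3ccccc3)c(Cc3ccc(OCc4ccccc4)cc3)c(OCc3ccccc3)c12 | intermediate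
14 | (2R,3R)-5,7-bis(benzyloxy)-6-[4-(benzyloxy)benzyl]-2-[4-(benzyloxy)phenyl]-8-bromo-3-(trimethylsilyloxy)chroman-4-one | O=C1c2c(c(Br)c(OCc3ccccc3)c(Cc3ccc(OCc4ccccc4)cc3)c2OCc2ccccc2)O[C@H](c2ccc(OCc3ccccc3)cc2)[C@H]1O[Si](C)(C)C | intermediate
15 | (2R,3R)-5,7-bis(benzyloxy)-6-[4-(benzyloxy)benzyl]-2-[4-(benzyloxy)phenyl]-8-bromo-3-hydroxychroman-4-one | O=C1c2c(c(Br)c(OCc3ccccc3)c(Cc3ccc(OCc4ccccc4)cc3)c2OCc2ccccc2)O[C@H](c2ccc(OCc3ccccc3)cc2)[C@H]1O | intermediate
16 | gericudranin E, (2R,3R)-3,5,7-trihydroxy-6-(4-hydroxybenzyl)-2-(4-hydroxyphenyl)chroman-4-one | O=C1c2c(cc(O)c(Cc3ccc(O)cc3)c2O)O[C@H](c2ccc(O)cc2)[C@H]1O | target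

**Step count and weak points**

Total steps: 6. Longest linear sequence: 6 (1 → 3 → 5 → 7 → 9 → 15 → 16).

Most likely to fail, first: step 5. The catalyst may give low ee or stall on this crowded, electron-rich chalcone; the ee of 15 is checked by chiral HPLC and raised by recrystallisation. The fallback sets out from 9 and comes back at 15, and moves the stereo-determining event from C–O bond formation to an alkene epoxidation. The 2'-OH of 9 is capped (NaH, MeOCH2Cl, THF) to give the 2'-O-methoxymethyl chalcone F1. Juliá–Colonna epoxidation (poly-L-leucine, urea–H2O2, DBU, THF) gives the (αR,βS)-epoxy ketone F2. HCl in MeOH–THF then removes the acetal, and the freed phenol opens the epoxide at the benzylic carbon with inversion to give 15.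

Second: step 3. The cation may attack only slowly at a carbon flanked by two benzyloxy groups, or 6 may condense with itself. The fallback sets out from 5 and comes back at 7, and replaces the Friedel–Crafts reaction by a cross-coupling. Iodination of the same carbon (N-iodosuccinimide, cat. CF3CO2H, MeCN) gives 1-[2,4-bis(benzyloxy)-5-bromo-6-hydroxy-3-iodophenyl]ethan-1-one F3. Commercial 4-(benzyloxy)benzyl chloride, zinc dust and LiCl in THF give [4-(benzyloxy)benzyl]zinc chloride F4. Negishi coupling (Pd(OAc)2, SPhos, THF, rt, phenol first converted into its sodium salt with NaH) at the C–I bond, which reacts before C–Br, gives 7.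

Third: step 6. Five bonds are cleaved in one pot, so over-reduction at C2–O1 or C4, or a stalled debromination, is possible. The fallback sets out from 15 and comes back at 16, and separates the two events. BCl3 with pentamethylbenzene as benzyl-cation trap (CH2Cl2, −78 °C) removes the four benzyl ethers without hydrogen to give (2R,3R)-8-bromo-3,5,7-trihydroxy-6-(4-hydroxybenzyl)-2-(4-hydroxyphenyl)chroman-4-one F5. A few minutes under H2 with Pd/C and NaOAc in MeOH then cleave only the C–Br bond to give 16.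

**Further compounds**

F1 | step 5 | (E)-1-[2,4-bis(benzyloxy)-3-[4-(benzyloxy)benzyl]-5-bromo-6-(methoxymethoxy)phenyl]-3-[4-(benzyloxy)phenyl]prop-2-en-1-one | COCOc1c(Br)c(OCc2ccccc2)c(Cc2ccc(OCc3ccccc3)cc2)c(OCc2ccccc2)c1C(=O)/C=C/c1ccc(OCc2ccccc2)cc1
F2 | step 5 | [2,4-bis(benzyloxy)-3-[4-(benzyloxy)benzyl]-5-bromo-6-(methoxymethoxy)phenyl][(2R,3S)-3-[4-(benzyloxy)phenyl]oxiran-2-yl]methanone | COCOc1c(Br)c(OCc2ccccc2)c(Cc2ccc(OCc3ccccc3)cc2)c(OCc2ccccc2)c1C(=O)[C@@H]1O[C@H]1c1ccc(OCc2ccccc2)cc1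
F3 | step 3 | 1-[2,4-bis(benzyloxy)-5-bromo-6-hydroxy-3-iodophenyl]ethan-1-one | CC(=O)c1c(O)c(Br)c(OCc2ccccc2)c(I)c1OCc1ccccc1
F4 | step 3 | [4-(benzyloxy)benzyl]zinc chloride | Cl[Zn]Cc1ccc(OCc2ccccc2)cc1
F5 | step 6 | (2R,3R)-8-bromo-3,5,7-trihydroxy-6-(4-hydroxybenzyl)-2-(4-hydroxyphenyl)chroman-4-one | O=C1c2c(c(Br)c(O)c(Cc3ccc(O)cc3)c2O)O[C@H](c2ccc(O)cc2)[C@H]1O
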